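Follow the rate. Two flasks, amber and blue, differ in their charge of protonated nucleophile.

- amber: electrophile 0.34 M; protonated nucleophile 0.410 M; solid base 0.102 M; time 4.0 d
- blue: electrophile 0.34 M; protonated nucleophile 0.610 M; solid base 0.102 M; time 4.0 d

* part of the electrophile that has reacted at the end, amber
* part of the electrophile that has reacted at the end, blue
* what raising the concentration of protonated nucleophile from its lowest to its highest value here does to the part of the electrophile that has reacted (changes below 5 percentage points count as none) (it falls / no change / it rises)

- amounts and yields of acid set free count crystals too
- given per volume of solution although it is solid: solid base, crystals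
- at the start none of the solid base is in solution
- run time (amber): 4.0 d

    electrophile + nucleophile → acid set free + target (k1 = 0.35 L mol⁻¹ h⁻¹)
    nucleophile + acid set free ⇌ protonated nucleophile, settled at all times (K2 = 500 L mol⁻¹)
    acid set free + free base ⇌ salt of the base, settled at all times (K3 = 1100 L mol⁻¹)
    acid set free → by-product carried off (k4 = 0.042 h⁻¹)
    solid base ⇌ free base, rate k5*(cs5 - [free base]) while solid is left; crystals form when [free base] > cs5 (cs5 = 38 mM, k5 = 0.020 h⁻¹)
    crystals ⇌ acid set free, rate k6*(cs6 - [acid set free]) while solid is left; crystals form when [acid set free] > cs6 (cs6 = 10 mM, k6 = 2.3 h⁻¹)

This is my own reckoning. Electrophile takes free nucleophile to target and acid set free. The acid protonates nucleophile, and above 10 mM it falls out as crystals, which answer at 2.3 h⁻¹, far faster than the acid is lost at 0.042 h⁻¹. So I hold [acid set free] at 10 mM. Then one nucleophile in 6.00 is free, and the rate is the pinned constant 0.0583 L mol⁻¹ h⁻¹, which is 0.35 L mol⁻¹ h⁻¹ divided by that number, an apparent second-order constant, times electrophile times free and protonated nucleophile together.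

Amber starts at 8.13 mM h⁻¹, more than the 1.18 mM h⁻¹ that acid loss and dissolving base take away, so crystals grow. Over 4.0 d that rate would come to 0.780 M, more than the 0.34 M charged, so it must slow. Two factors slow it: the fraction of electrophile left and the fraction of nucleophile left. Their ratio grows as the exponential of nucleophile excess times pinned constant times time, reaching 1.48 in amber. That leaves 26.2% of the electrophile and 38.8% of the nucleophile, so amber's final rate is 0.102 of its first, and 73.8% has reacted. Blue, with its larger excess, keeps 11.1%, so 88.9% has reacted.

The forecast says 70% for amber (62% to 77%) and 84% for blue (76% to 90%), and that the part reacted: it rises. Both its central numbers lie below my figures. Its ground: “More protonated nucleophile at that same pinned acid level means proportionally more free nucleophile”.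

The simulation gives 70.7% for amber and 85.6% for blue; the part reacted: it rises, by 15 percentage points.

My amber figure stands 3 points above the simulation, where [acid set free] read 0.0113 M at 2.00 d, above 10 mM. The neighbour flask is blue with 0.15 M of protonated nucleophile, less than the 0.34 M of electrophile, so nucleophile is the limiting reagent and the excess turns negative. The same pinned constant, 0.0583 L mol⁻¹ h⁻¹, leaves 65.9% of the electrophile. That neighbour flask ended with 66.5% of its electrophile left, at 0.00994 M of acid set free beside 0.120 M of crystals.

All constants are invented, and the outcome is calculated.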